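## Structural features

The target is a carbon-linked biisoflavone. Unit G is a genistein skeleton (5,7-dihydroxy-3-(4-hydroxyphenyl)chromen-4-one) and unit D a daidzein skeleton (7-hydroxy-3-(4-hydroxyphenyl)chromen-4-one), and C8 of ring A(G) is bonded to C3' of ring B(D). There are six rings, five phenolic hydroxyls and no stereocentre. The biaryl axis has three ortho substituents (O7 and O1 on the G side, O4' on the D side), all small, so no stable atropisomer is expected and nothing stereochemical has to be set. The fragile parts are the two pyranone rings C, whose C2 is a vinylogous ester carbon that hydroxide, alkoxides and amines attack with ring opening, and the electron-rich phloroglucinol-type ring A(G), which is easily oxidised. The real difficulty is the C8(G)–C3'(D) bond: it joins a hindered chromone position, where C6 and C8 compete, to the carbon ortho to a phenol. The key step exploits the pattern of ring B(D): C4'(D)–OH sits between the biaryl carbon C3'(D) and C5'(D)–H, para to C1'(D). That is the pattern of a phenol built from a ketone unit CH2–CO–CH3 (C3', C4', C5') and a 2-substituted malondialdehyde unit (C2', C1', C6'). The biaryl bond can therefore exist beforehand as an sp2–sp3 bond C8(G)–CH2, which a sigmatropic shift from O7 can deliver, and the substituent left at C1'(D) is the handle for the rest of unit D.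

## Logic of the disconnections

17 ⇒ 16. The five O–CH3 bonds are cut (O5, O7, O4' of unit G; O7, O4' of unit D). Free phenols would interfere with the base of step 6 and the oxidant of step 9, and 1 already carries a methyl ether at O4'(G). The gain is a single protecting group removed in one operation. The forward step must cleave five aryl methyl ethers, two of them next to the biaryl axis, without a nucleophile that opens the pyranones.

16 ⇒ 14 (through 15). O1(D)–C2(D) is cut and the aryl bond at C3(D) is moved back to the neighbouring carbon. This turns the 3-arylchromone into an enone that an aldehyde at C1'(D) can supply. Ring C(D) disappears. The forward oxidative aryl shift needs an electron-rich, phenol-free migrating ring (hence the ether made in step 7) and an oxidant that prefers the enone to ring A(G).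

14 ⇒ 12 + 13. The enone Cα=Cβ bond (future C3(D)–C2(D)) is cut as an aldol condensation. This splits off ring A(D) with its oxygens as a commercial acetophenone and makes the end of the route convergent. The forward condensation must run without hydroxide or alkoxide, because ring C(G) would open at C2(G).

12 ⇒ 11. The O4'(D)–CH3 bond is cut. The gain is only that 11 is the direct benzannulation product. The forward methylation must precede the aldol and the oxidation, since a free para-hydroxyl deactivates the aldehyde and would be oxidised.

11 ⇒ 6 + 9 (key disconnection). C2'(D)–C3'(D) and C5'(D)–C6'(D) are cut. Ring B(D) falls apart into a three-carbon ketone side chain on C8(G) and a symmetric three-carbon dielectrophile, and the hindered biaryl bond becomes a benzylic C–C bond. No cross-coupling and no regiochemical choice remain. The forward step needs both α-carbons of 6 to react in turn under a base that spares ring C(G).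

9 ⇒ 7. The three bonds from the central carbon to the formyl carbons are cut (two replace C–H, one replaces C–Br, and the carboxyl carbon is lost). This leads to a commodity two-carbon acid in one operation. The forward hydrolysis must stop at the stage that keeps one enamine.

6 ⇒ 5. The side-chain C=O is traced back to a terminal alkene. The allyl group is what a sigmatropic shift can place on C8(G). The forward oxidation must be Markovnikov and must meet no free ortho-phenol, which would cyclise onto the alkene.

5 ⇒ 4. The O5–CH3 and O7–CH3 bonds are cut. The gain is that the rearrangement product is used as formed. The forward step must methylate the chelated 5-hydroxyl as well.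

4 ⇒ 3. The C8(G)–CH2 bond is cut by a retro-[3,3] shift that moves the allyl group to O7. A C–C bond at the hindered C8 is thus made intramolecularly, without halogenation or a metal. The forward rearrangement must go to C8 and not to C6.

3 ⇒ 1 + 2. The O7–CH2 bond is cut. Both fragments are commercial, and 1 carries the whole of unit G. The forward alkylation must be selective for O7, which the hydrogen bond of O5–H to the carbonyl secures.

## Other disconnections considered

Alternative 1: The cut lies in ring A(G), between C8(G) and one of its two oxygen-bearing neighbours (drawn as C7(G)–C8(G); the two are equivalent in the product). Ring A(G) becomes a triketide masked as the pyrone A1, 6-[(5-bromo-2-methoxyphenyl)methyl]-4-methoxy-2H-pyran-2-one.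
- Forward key step: Mg(OMe)2 in methanol would open the lactone of A1 to the keto ester A2, methyl 6-(5-bromo-2-methoxyphenyl)-3-methoxy-5-oxohex-2-enoate. Its benzylic carbanion would attack the ester in a Claisen condensation, and enolisation would give the symmetric resorcinol A3.
- Correction of geometry: A2 inherits its alkene from the pyrone ring, where the ester carbon and the chain carbon are cis. Methoxy outranks the chain carbon and lies trans to the ester, so A2 is the 2E isomer, not 2Z.
- In its favour: the biaryl bond is present from the start as an aryl–CH2 bond, so no hindered coupling is needed. The symmetry of A3 removes any site choice in the later acylation. The bromide at C1'(D) would allow a late Suzuki coupling with 3-iodo-7-methoxy-4H-chromen-4-one A4 to attach unit D.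
- Against it here: the ester of A2 is a vinylogous carbonate and a weak electrophile. The nucleophile is a singly activated, ortho-substituted benzylic carbon, and the more acidic C4 methylene of A2 can simply return to A1. After A3 the whole of unit G (deoxybenzoin, one-carbon insertion, ring C) still has to be built, whereas 1 supplies it.
- Comparison: on structure the two plans are equal in avoiding a cross-coupling for the hindered bond. On mechanism both are base-mediated condensations driven by aromatisation. Alternative 1 is the better in chemoselectivity, since no base-sensitive pyranone is present in its key step, and the better in hazard, since the Suzuki end avoids thallium. The chosen plan closes onto a more reactive aldehyde. On step economy, A1 (about three steps), the key step, about three steps to unit G, borylation, coupling with A4 (two steps of its own) and deprotection come to about eleven or twelve against ten.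

Alternative 2: The cut is C4–C4a in both units, so both pyranone rings C are opened to 3-aryloxy-2-arylacrylic acids held in the bis(acrylic acid) A5.
- Forward key step: in Eaton's reagent (P2O5 in methanesulfonic acid) the two acids of A5 would give acylium ions that attack C4a(D) and C4a(G) and close both rings C, giving the tetra-O-methyl ether A6 with O7(G) free.
- In its favour: two rings form in one metal-free operation at the end, with no thallium. In unit G only C4a is available ortho to the ether oxygen, so that closure has no site choice.
- Against it here: the disconnection does nothing for the C8(G)–C3'(D) bond, so A5 must already contain it and a tri-ortho-substituted coupling is pushed into the preparation of A5. Only the Z acids (carboxyl cis to aryloxy) can close. The aryl enol ethers are acid-labile. Closure in unit D can go para or ortho to the methoxy group. The free phenol of A5 can be acylated or sulfonylated in the medium.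
- Comparison: Alternative 2 is the better in rings closed per step (two against one) and the equal on stereochemistry (none). It is weaker on the central structural problem and on regiocontrol in unit D. A5 needs three aryl building blocks, a hindered O-vinylation and a biaryl coupling, so the total would probably exceed ten steps.

Alternative 3: Three bonds of ring A(G) are cut: C8(G)–C8a(G), C6(G)–C7(G) and C4a(G)–C8a(G). This leads back to 3-ethoxycyclobut-2-en-1-one A7 and the siloxyalkyne A8, {[(5-bromo-2-methoxyphenyl)ethynyl]oxy}tri(propan-2-yl)silane.
- Forward key step: heating A7 with A8 in toluene would run a pericyclic cascade (4π opening to a vinylketene, [2+2] addition to the alkyne, 4π opening, 6π closure, tautomerisation) to the phenol A9.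
- In its favour: the conditions are neutral and the regiochemistry is fixed by the cascade. The three oxygens come out differentiated (free hydroxyl at C8a, silyl ether at C7, ethyl ether at C5), so later acylation at C4a is directed by the free phenol. The biaryl bond is again present beforehand, as the aryl–alkyne bond, and the bromide allows the same Suzuki end with A4.
- Against it here: A7 is a sensitive, non-commercial cyclobutenone. A8 needs an ynolate synthesis with organolithium reagents beside an aryl bromide, where halogen–lithium exchange threatens. The oxygen differentiation is more than the target needs. Ring A(G) is again built from scratch, and C6 still competes with C4a in the acylation.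
- Comparison: Alternative 3 is the better in mildness and regiocontrol of the key step and the equal in avoiding a cross-coupling for the hindered bond. It is weaker in access to its two precursors and in step economy, with an estimated twelve to thirteen steps against ten.

Key step: step 6

Assumption: the biaryl axis of the target and of all intermediates is taken not to be configurationally stable at room temperature, so no axial descriptor is assigned.
Assumption: in step 5 the bromine of 7 is taken to leave as positive halogen, written as BrCl, when the third formyl equivalent enters at the central carbon of the 2-bromovinamidinium stage.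

## Route

Step 1
Reactants: 1 biochanin A; 2 allyl bromide
Product: 3 5-hydroxy-3-(4-methoxyphenyl)-7-(prop-2-en-1-yloxy)-4H-chromen-4-one
Conditions: K2CO3 (1.5 equiv), 2 (1.1 equiv), acetone, reflux
Reagents that add atoms: none
Why: Williamson ether synthesis (SN2): the 7-hydroxyl is the most acidic phenol of 1, while the 5-hydroxyl is held in a hydrogen bond to the C4 carbonyl and should not react with a weak base and one equivalent of 2.

Step 2
Reactants: 3 5-hydroxy-3-(4-methoxyphenyl)-7-(prop-2-en-1-yloxy)-4H-chromen-4-one
Product: 4 5,7-dihydroxy-3-(4-methoxyphenyl)-8-(prop-2-en-1-yl)-4H-chromen-4-one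
Conditions: N,N-diethylaniline, 200 °C, argon
Reagents that add atoms: none
Why: Aromatic Claisen rearrangement, a [3,3]-sigmatropic shift followed by enolisation; in a 7-allyloxybenzopyranone the C7–C8 bond has the higher double-bond character, so the allyl group should migrate mainly to C8 and not to C6.

Step 3
Reactants: 4 5,7-dihydroxy-3-(4-methoxyphenyl)-8-(prop-2-en-1-yl)-4H-chromen-4-one
Product: 5 5,7-dimethoxy-3-(4-methoxyphenyl)-8-(prop-2-en-1-yl)-4H-chromen-4-one
Conditions: MeI (excess), K2CO3, DMF, 40 °C
Reagents that add atoms: iodomethane, CI
Why: Double Williamson methylation; the chelated 5-hydroxyl needs the polar solvent, excess MeI and gentle heating. Capping both phenols prevents oxypalladation to a 2-methylbenzofuran in step 4 and leaves only C–H acids for step 6.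

Step 4
Reactants: 5 5,7-dimethoxy-3-(4-methoxyphenyl)-8-(prop-2-en-1-yl)-4H-chromen-4-one
Product: 6 5,7-dimethoxy-3-(4-methoxyphenyl)-8-(2-oxopropyl)-4H-chromen-4-one
Conditions: PdCl2 (10 mol %), CuCl (1 equiv), O2 (1 atm), DMF/H2O 7:1, rt
Reagents that add atoms: water, O
Why: Tsuji–Wacker oxidation: Markovnikov hydroxypalladation of the terminal alkene and β-hydride elimination give the methyl ketone, as with other allylarenes, while CuCl and O2 return the reduced palladium to the divalent state. The electron-poor enol ether double bond of ring C(G) should not compete.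

Step 5
Reactants: 7 bromoacetic acid
Product: 9 2-[(dimethylamino)methylidene]propanedial, via bis(iminium) dichloride 8 (not isolated)
Conditions: POCl3 (3 equiv), DMF, 0 → 90 °C; then ice, aq. K2CO3, 0 °C → rt
Reagents that add atoms: N,N-dimethylformamide, CN(C)C=O; water, O
Why: Vilsmeier–Haack–Arnold formylation: the chloroiminium ion formylates the α-carbon of 7 twice with loss of CO2, and a third formyl equivalent replaces bromine at the central carbon to give 8. Mild aqueous carbonate then hydrolyses two of the three iminium groups and leaves the push–pull enamine dialdehyde 9.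

Step 6
Reactants: 6 5,7-dimethoxy-3-(4-methoxyphenyl)-8-(2-oxopropyl)-4H-chromen-4-one; 9 2-[(dimethylamino)methylidene]propanedial
Product: 11 4-hydroxy-3-[5,7-dimethoxy-3-(4-methoxyphenyl)-4-oxo-4H-chromen-8-yl]benzaldehyde, via open-chain keto dialdehyde 10 (not isolated)
Conditions: KOtBu (2.2 equiv), THF, 4 Å MS, −20 °C → rt; then AcOH
Reagents that add atoms: none
Why: KOtBu deprotonates 6 at its more acidic benzylic carbon; this enolate adds to the aminomethylene carbon of 9, the β-position of both enals, and expels dimethylamine to give 10 (bond C2'(D)–C3'(D)). A second equivalent of base forms the enolate on the methyl side, which adds to one of the two equivalent formyl groups (bond C5'(D)–C6'(D)); loss of water and tautomerisation of the cyclohexadienone give the phenoxide of 11. The closest known reaction type is the [3+3] phenol synthesis from ketones with two enolisable α-positions and nitromalonaldehyde, vinamidinium salts or triformylmethane. Ring B(D) closes by a 6-(enolendo)-exo-trig aldol addition (enolendo, not enolexo, because both enolate carbons C4'(D) and C5'(D) lie in the new ring), and aromatisation makes the closure irreversible. No stereocentre is formed. No regiochemical choice arises, since the three-carbon unit is symmetric and both α-carbons must enter the ring, so the hydroxyl must come out next to C8(G) and para to the surviving formyl group. The selectivity needed is against nucleophilic opening of ring C(G) at C2(G); the non-nucleophilic base, the low temperature, the sieves that take up the water of condensation and the acidic quench should secure it.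

Step 7
Reactants: 11 4-hydroxy-3-[5,7-dimethoxy-3-(4-methoxyphenyl)-4-oxo-4H-chromen-8-yl]benzaldehyde
Product: 12 3-[5,7-dimethoxy-3-(4-methoxyphenyl)-4-oxo-4H-chromen-8-yl]-4-methoxybenzaldehyde
Conditions: MeI, K2CO3, acetone, reflux
Reagents that add atoms: iodomethane, CI
Why: Williamson methylation of the acidic 4-hydroxybenzaldehyde-type phenol; the ether blocks phenol oxidation by Tl(NO3)3 in step 9 and restores the electrophilicity of the aldehyde for step 8.

Step 8
Reactants: 12 3-[5,7-dimethoxy-3-(4-methoxyphenyl)-4-oxo-4H-chromen-8-yl]-4-methoxybenzaldehyde; 13 2-hydroxy-4-methoxyacetophenone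
Product: 14 (2E)-3-{3-[5,7-dimethoxy-3-(4-methoxyphenyl)-4-oxo-4H-chromen-8-yl]-4-methoxyphenyl}-1-(2-hydroxy-4-methoxyphenyl)prop-2-en-1-one
Conditions: BF3·OEt2 (3 equiv), 1,4-dioxane, rt; then aq. MeOH, 50 °C
Reagents that add atoms: none
Why: Lewis acid-mediated Claisen–Schmidt condensation: boron binds the chelating 2-hydroxy ketone, which enolises and adds to the BF3-activated aldehyde, and acid-promoted dehydration gives the conjugated (E)-enone. No alkoxide or hydroxide is present, so ring C(G) is not opened, and the boron-bound phenol cannot close to a flavanone before work-up.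

Step 9
Reactants: 14 (2E)-3-{3-[5,7-dimethoxy-3-(4-methoxyphenyl)-4-oxo-4H-chromen-8-yl]-4-methoxyphenyl}-1-(2-hydroxy-4-methoxyphenyl)prop-2-en-1-one
Product: 16 5,7-dimethoxy-8-[2-methoxy-5-(7-methoxy-4-oxo-4H-chromen-3-yl)phenyl]-3-(4-methoxyphenyl)-4H-chromen-4-one, via rearranged dimethyl acetal 15 (not isolated)
Conditions: Tl(NO3)3·3H2O (1.1 equiv), MeOH/CH2Cl2, rt; then 10% aq. HCl, reflux
Reagents that add atoms: none
Why: Oxidative 1,2-aryl shift of a 2'-hydroxychalcone: methoxythallation of the enone, migration of the electron-rich 4-methoxyaryl ring from Cβ to Cα with reduction of trivalent to monovalent thallium, and capture by methanol give racemic acetal 15. Its stereocentre disappears when acid closes ring C(D) by attack of the phenol on the oxocarbenium ion and loss of methanol.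

Step 10
Reactants: 16 5,7-dimethoxy-8-[2-methoxy-5-(7-methoxy-4-oxo-4H-chromen-3-yl)phenyl]-3-(4-methoxyphenyl)-4H-chromen-4-one
Product: 17 5,7-dihydroxy-8-[2-hydroxy-5-(7-hydroxy-4-oxo-4H-chromen-3-yl)phenyl]-3-(4-hydroxyphenyl)-4H-chromen-4-one (CNP0500144.0)
Conditions: BBr3 (12 equiv), CH2Cl2, −78 °C → rt; then MeOH, H2O
Reagents that add atoms: none
Why: Lewis acid ether cleavage: each methoxy oxygen binds BBr3 and bromide removes the methyl group by SN2, and aqueous methanol then hydrolyses the aryl borates. The benzopyranone rings tolerate the acidic, non-basic conditions.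

## Compound list

1 | biochanin A, 5,7-dihydroxy-3-(4-methoxyphenyl)-4H-chromen-4-one | COc1ccc(cc1)-c1coc2cc(O)cc(O)c2c1=O | starting material
2 | allyl bromide, 3-bromoprop-1-ene | C=CCBr | starting material
3 | 5-hydroxy-3-(4-methoxyphenyl)-7-(prop-2-en-1-yloxy)-4H-chromen-4-one | C=CCOc1cc(O)c2c(c1)occ(-c1ccc(OC)cc1)c2=O | intermediate
4 | 5,7-dihydroxy-3-(4-methoxyphenyl)-8-(prop-2-en-1-yl)-4H-chromen-4-one | C=CCc1c(O)cc(O)c2c(=O)c(-c3ccc(OC)cc3)coc12 | intermediate
5 | 5,7-dimethoxy-3-(4-methoxyphenyl)-8-(prop-2-en-1-yl)-4H-chromen-4-one | C=CCc1c(OC)cc(OC)c2c(=O)c(-c3ccc(OC)cc3)coc12 | intermediate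
6 | 5,7-dimethoxy-3-(4-methoxyphenyl)-8-(2-oxopropyl)-4H-chromen-4-one | CC(=O)Cc1c(OC)cc(OC)c2c(=O)c(-c3ccc(OC)cc3)coc12 | intermediate
7 | bromoacetic acid | OC(=O)CBr | starting material
8 | [2-(dimethylaminomethylidene)propane-1,3-diylidene]bis(dimethylammonium) dichloride, formed in the flask and not isolated | CN(C)C=C(C=[N+](C)C)C=[N+](C)C.[Cl-].[Cl-] | intermediate
9 | 2-[(dimethylamino)methylidene]propanedial | CN(C)C=C(C=O)C=O | intermediate
10 | 2-{2-[5,7-dimethoxy-3-(4-methoxyphenyl)-4-oxo-4H-chromen-8-yl]-3-oxobutylidene}propanedial, drawn as the neutral racemic C–H tautomer, present in the flask as its delocalised potassium dienolate and not isolated | CC(=O)C(C=C(C=O)C=O)c1c(OC)cc(OC)c2c(=O)c(-c3ccc(OC)cc3)coc12 | intermediate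
11 | 4-hydroxy-3-[5,7-dimethoxy-3-(4-methoxyphenyl)-4-oxo-4H-chromen-8-yl]benzaldehyde | O=Cc1ccc(O)c(-c2c(OC)cc(OC)c3c(=O)c(-c4ccc(OC)cc4)coc23)c1 | intermediate
12 | 3-[5,7-dimethoxy-3-(4-methoxyphenyl)-4-oxo-4H-chromen-8-yl]-4-methoxybenzaldehyde | O=Cc1ccc(OC)c(-c2c(OC)cc(OC)c3c(=O)c(-c4ccc(OC)cc4)coc23)c1 | intermediate
13 | 2-hydroxy-4-methoxyacetophenone, 1-(2-hydroxy-4-methoxyphenyl)ethan-1-one | CC(=O)c1ccc(OC)cc1O | starting material
14 | (2E)-3-{3-[5,7-dimethoxy-3-(4-methoxyphenyl)-4-oxo-4H-chromen-8-yl]-4-methoxyphenyl}-1-(2-hydroxy-4-methoxyphenyl)prop-2-en-1-one | COc1ccc(C(=O)/C=C/c2ccc(OC)c(-c3c(OC)cc(OC)c4c(=O)c(-c5ccc(OC)cc5)coc34)c2)c(O)c1 | intermediate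
15 | 2-{3-[5,7-dimethoxy-3-(4-methoxyphenyl)-4-oxo-4H-chromen-8-yl]-4-methoxyphenyl}-1-(2-hydroxy-4-methoxyphenyl)-3,3-dimethoxypropan-1-one, racemic, not isolated | COc1ccc(C(=O)C(C(OC)OC)c2ccc(OC)c(-c3c(OC)cc(OC)c4c(=O)c(-c5ccc(OC)cc5)coc34)c2)c(O)c1 | intermediate
16 | 5,7-dimethoxy-8-[2-methoxy-5-(7-methoxy-4-oxo-4H-chromen-3-yl)phenyl]-3-(4-methoxyphenyl)-4H-chromen-4-one | COc1ccc2c(c1)occ(-c1ccc(OC)c(-c3c(OC)cc(OC)c4c(=O)c(-c5ccc(OC)cc5)coc34)c1)c2=O | intermediate
17 | 5,7-dihydroxy-8-[2-hydroxy-5-(7-hydroxy-4-oxo-4H-chromen-3-yl)phenyl]-3-(4-hydroxyphenyl)-4H-chromen-4-one | O=c1c(-c2ccc(O)c(-c3c(O)cc(O)c4c(=O)c(-c5ccc(O)cc5)coc34)c2)coc2cc(O)ccc12 | target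

## Step count and least certain steps

Total: 10 steps. Longest linear sequence: 9 steps (steps 1–4 and 6–10 from 1); step 5 is a one-step branch.

**Step 6 (key step).** The most likely failure is incomplete ring closure: after the first C–C bond the intermediate rests as a delocalised, weakly electrophilic dienolate, and the second enolisation is slow. Alongside this, the hydroxide and dimethylamine that the condensation releases may open ring C(G) if the mixture has to be warmed. The fallback gives up the coupling-free biaryl construction; it sets out from 1 and returns at 12.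
- Exhaustive methylation of 1 (MeI, K2CO3, DMF) gives 5,7-dimethoxy-3-(4-methoxyphenyl)-4H-chromen-4-one F1.
- Electrophilic iodination (I2, CF3CO2Ag, CH2Cl2) gives 8-iodo-5,7-dimethoxy-3-(4-methoxyphenyl)-4H-chromen-4-one F2. C8 is the site that fully methylated 5,7-dioxygenated chromones are expected to favour; any 6-iodide would have to be separated.
- Suzuki–Miyaura coupling of F2 with purchased (5-formyl-2-methoxyphenyl)boronic acid F3 (Pd(OAc)2, SPhos, K3PO4, toluene/H2O, 90 °C) gives 12 directly. This accepts a tri-ortho-substituted cross-coupling.

**Step 2.** The most likely failure is poor site selectivity: the hydrogen-bonded 5-hydroxyl weakens the bond fixation that directs the shift to C8, so part of the allyl group may migrate to C6, and at 200 °C the ortho-allylphenol may cyclise onto the alkene. The fallback changes the substrate so that the benzopyranone alone decides the site; it sets out from 3 and returns at 5.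
- Methylation of the chelated phenol of 3 (MeI, K2CO3, DMF, 40 °C) gives 5-methoxy-3-(4-methoxyphenyl)-7-(prop-2-en-1-yloxy)-4H-chromen-4-one F4.
- Claisen rearrangement of F4 (N,N-diethylaniline, 200 °C) gives 7-hydroxy-5-methoxy-3-(4-methoxyphenyl)-8-(prop-2-en-1-yl)-4H-chromen-4-one F5.
- Methylation of F5 (MeI, K2CO3, acetone) gives 5.

**Step 8.** The most likely failure is slow condensation of the hindered, electron-rich aldehyde, with partial cleavage of the peri 5-methoxy group by the Lewis acid or cyclisation of the product to a flavanone during work-up. The fallback replaces the aldol by a neutral olefination; it sets out from 13 and returns at 14.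
- α-Bromination of 13 (CuBr2, EtOAc/CHCl3, reflux) gives 2-bromo-1-(2-hydroxy-4-methoxyphenyl)ethan-1-one F6.
- PPh3 (toluene, rt) gives [2-(2-hydroxy-4-methoxyphenyl)-2-oxoethyl]triphenylphosphonium bromide F7.
- Aqueous Na2CO3 gives the stabilised ylide 1-(2-hydroxy-4-methoxyphenyl)-2-(triphenyl-λ5-phosphanylidene)ethan-1-one F8.
- Wittig reaction of F8 with 12 (toluene, reflux) should give the (E)-enone 14 without acid or base.

**Step 9.** The most likely failure is diversion of the oxidation: the free 2'-hydroxychalcone may cyclise oxidatively to an aurone or flavone, or trivalent thallium may attack the electron-rich ring A(G) instead of the enone. The fallback masks the phenol as a ring ether and uses no thallium; it sets out from 14 and returns at 16.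
- Isomerisation of 14 (NaOAc, EtOH, reflux) gives the racemic flavanone 2-{3-[5,7-dimethoxy-3-(4-methoxyphenyl)-4-oxo-4H-chromen-8-yl]-4-methoxyphenyl}-7-methoxy-2,3-dihydro-4H-chromen-4-one F9.
- The known oxidative 2,3-aryl migration of flavanones with a trivalent iodine reagent (PhI(OAc)2, HC(OMe)3, cat. H2SO4, rt) should convert F9 into 16. The electron-rich migrating ring favours the shift over simple dehydrogenation.

## Further compounds

F1 | step 6 | 5,7-dimethoxy-3-(4-methoxyphenyl)-4H-chromen-4-one | COc1ccc(cc1)-c1coc2cc(OC)cc(OC)c2c1=O
F2 | step 6 | 8-iodo-5,7-dimethoxy-3-(4-methoxyphenyl)-4H-chromen-4-one | COc1ccc(cc1)-c1coc2c(I)c(OC)cc(OC)c2c1=O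
F3 | step 6 | (5-formyl-2-methoxyphenyl)boronic acid, purchased | COc1ccc(C=O)cc1B(O)O
F4 | step 2 | 5-methoxy-3-(4-methoxyphenyl)-7-(prop-2-en-1-yloxy)-4H-chromen-4-one | C=CCOc1cc(OC)c2c(c1)occ(-c1ccc(OC)cc1)c2=O
F5 | step 2 | 7-hydroxy-5-methoxy-3-(4-methoxyphenyl)-8-(prop-2-en-1-yl)-4H-chromen-4-one | C=CCc1c(O)cc(OC)c2c(=O)c(-c3ccc(OC)cc3)coc12
F6 | step 8 | 2-bromo-1-(2-hydroxy-4-methoxyphenyl)ethan-1-one | COc1ccc(C(=O)CBr)c(O)c1
F7 | step 8 | [2-(2-hydroxy-4-methoxyphenyl)-2-oxoethyl]triphenylphosphonium bromide | COc1ccc(C(=O)C[P+](c2ccccc2)(c2ccccc2)c2ccccc2)c(O)c1.[Br-]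
F8 | step 8 | 1-(2-hydroxy-4-methoxyphenyl)-2-(triphenyl-λ5-phosphanylidene)ethan-1-one | COc1ccc(C(=O)C=P(c2ccccc2)(c2ccccc2)c2ccccc2)c(O)c1
F9 | step 9 | 2-{3-[5,7-dimethoxy-3-(4-methoxyphenyl)-4-oxo-4H-chromen-8-yl]-4-methoxyphenyl}-7-methoxy-2,3-dihydro-4H-chromen-4-one, racemic | COc1ccc2c(c1)OC(CC2=O)c1ccc(OC)c(-c3c(OC)cc(OC)c4c(=O)c(-c5ccc(OC)cc5)coc34)c1
A1 | alternative 1 | 6-[(5-bromo-2-methoxyphenyl)methyl]-4-methoxy-2H-pyran-2-one | COc1cc(Cc2cc(Br)ccc2OC)oc(=O)c1
A2 | alternative 1 | methyl (2E)-6-(5-bromo-2-methoxyphenyl)-3-methoxy-5-oxohex-2-enoate | COC(=O)/C=C(/OC)CC(=O)Cc1cc(Br)ccc1OC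
A3 | alternative 1 | 2-(5-bromo-2-methoxyphenyl)-5-methoxybenzene-1,3-diol | COc1cc(O)c(-c2cc(Br)ccc2OC)c(O)c1
A4 | alternative 1 | 3-iodo-7-methoxy-4H-chromen-4-one | COc1ccc2c(c1)occ(I)c2=O
A5 | alternative 2 | 3-{2-[5-(1-carboxy-2-(3-methoxyphenoxy)ethenyl)-2-methoxyphenyl]-3-hydroxy-5-methoxyphenoxy}-2-(4-methoxyphenyl)prop-2-enoic acid, alkene geometries not fixed | COc1ccc(cc1)C(=COc1cc(OC)cc(O)c1-c1cc(ccc1OC)C(=COc1cccc(OC)c1)C(O)=O)C(O)=O
A6 | alternative 2 | 7-hydroxy-5-methoxy-8-[2-methoxy-5-(7-methoxy-4-oxo-4H-chromen-3-yl)phenyl]-3-(4-methoxyphenyl)-4H-chromen-4-one | COc1ccc(cc1)-c1coc2c(c1=O)c(OC)cc(O)c2-c1cc(ccc1OC)-c1coc2cc(OC)ccc2c1=O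
A7 | alternative 3 | 3-ethoxycyclobut-2-en-1-one | CCOC1=CC(=O)C1
A8 | alternative 3 | {[(5-bromo-2-methoxyphenyl)ethynyl]oxy}tri(propan-2-yl)silane | COc1ccc(Br)cc1C#CO[Si](C(C)C)(C(C)C)C(C)C
A9 | alternative 3 | 2-(5-bromo-2-methoxyphenyl)-5-ethoxy-3-{[tri(propan-2-yl)silyl]oxy}phenol | CCOc1cc(O)c(-c2cc(Br)ccc2OC)c(O[Si](C(C)C)(C(C)C)C(C)C)c1
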